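## Retrosynthetic overview

- The route rests on the benzene ring of the isochroman-1-one (C4a, C5, C6, C7, C8, C8a). It carries OMe at C6 and OH at C8, meta to each other and para/ortho to C8a, which bears the C1 carbonyl. This is the pattern a 1,1,3-trioxygenated butadiene leaves on an acetylenic ester.
- Last disconnection: the lactone bond C1–O2 (pyranone ring, closed second), together with release of the C3 hydroxyl (silyl ether) and the side-chain C7' ketone (dioxolane), leading back to salicylate 16.
- Key disconnection: C4a–C5 and C8–C8a of the benzene ring (closed first), leading back to silyloxy diene 13 and chiral ynoate 10.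
- Ynoate 10 comes from forming C4–C4a by opening (R)-epoxide 6 with lithiated methyl propiolate 7. The C3 stereocentre is set by hydrolytic kinetic resolution.
- Epoxide 6 comes from 8-nonenoic acid 1 (butyl ketone, dioxolane, epoxidation); diene 13 comes from methyl (E)-3-methoxybut-2-enoate 11.

Key step: step 8

Remark: target numbering follows isochroman-1-one (C1 carbonyl, O2, C3 carbinol carbon, C4, C4a, C5–C8, C8a); the side-chain ketone carbon is C7'.

## Route

Step 1
Reactants: 1 8-nonenoic acid
Product: 3 tridec-12-en-5-one, via non-8-enoyl chloride 2 (not isolated)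
Conditions: (COCl)2, cat. DMF, CH2Cl2, 0 °C to rt, evaporate; then n-BuMgCl (1.1 equiv), Fe(acac)3 (iron tris(acetylacetonate), 3 mol %), THF, −78 °C
Reagents that add atoms: n-butylmagnesium chloride, CCCC[Mg]Cl
Why: Acid chloride formation followed by iron-catalysed acylation of an alkyl Grignard reagent should stop at the ketone, because the catalysed coupling with the acid chloride is much faster at −78 °C than Grignard addition to the ketone, and the terminal alkene is inert.

Step 2
Reactants: 3 tridec-12-en-5-one
Product: 4 2-butyl-2-(oct-7-en-1-yl)-1,3-dioxolane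
Conditions: HOCH2CH2OH (5 equiv), p-TsOH·H2O (cat.), toluene, reflux, Dean–Stark
Reagents that add atoms: ethylene glycol, OCCO
Why: Acid-catalysed ketalisation with azeotropic removal of water masks the ketone against the acetylide chemistry that follows.

Step 3
Reactants: 4 2-butyl-2-(oct-7-en-1-yl)-1,3-dioxolane
Product: 5 rac-2-[6-(2-butyl-1,3-dioxolan-2-yl)hexyl]oxirane
Conditions: mCPBA, NaHCO3, CH2Cl2, 0 °C to rt
Reagents that add atoms: mCPBA, O=C(OO)c1cccc(Cl)c1
Why: Prilezhaev epoxidation of the only alkene, with NaHCO3 buffering the 3-chlorobenzoic acid so that the dioxolane is not touched; the epoxide is formed as the racemate.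

Step 4
Reactants: 5 rac-2-[6-(2-butyl-1,3-dioxolan-2-yl)hexyl]oxirane
Product: 6 (R)-2-[6-(2-butyl-1,3-dioxolan-2-yl)hexyl]oxirane
Conditions: (R,R)-(salen)Co(OAc) [salen = N,N'-bis(3,5-di-tert-butylsalicylidene)-1,2-cyclohexanediaminate; trivalent cobalt, formed from the divalent cobalt complex with AcOH in air] (0.5 mol %), H2O (0.55 equiv), THF, 0 °C to rt; chromatography
Reagents that add atoms: none
Why: Jacobsen hydrolytic kinetic resolution, in which the (R,R)-catalyst hydrolyses the (S)-enantiomer of an alkyl oxirane to the diol and leaves the (R)-epoxide, so the future C3 stereocentre is set by the catalyst and the polar diol is removed on silica.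

Step 5
Reactants: 6 (R)-2-[6-(2-butyl-1,3-dioxolan-2-yl)hexyl]oxirane; 7 methyl propiolate
Product: 9 methyl (R)-11-(2-butyl-1,3-dioxolan-2-yl)-5-hydroxyundec-2-ynoate, via methyl 3-lithiopropiolate 8 (not isolated)
Conditions: 7 (2.5 equiv), n-BuLi, THF, −78 °C; BF3·OEt2; then 6, −78 °C; aq. NH4Cl quench at −78 °C
Reagents that add atoms: none
Why: Yamaguchi-type BF3-promoted opening of a terminal epoxide by a lithium acetylide occurs by SN2 attack at the unsubstituted carbon (forming C4–C4a), so the C–O bond at the stereocentre is not broken and the (R) configuration is carried over; the dioxolane should survive BF3·OEt2 in THF at −78 °C.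

Step 6
Reactants: 9 methyl (R)-11-(2-butyl-1,3-dioxolan-2-yl)-5-hydroxyundec-2-ynoate
Product: 10 methyl (R)-5-(tert-butyldimethylsilyloxy)-11-(2-butyl-1,3-dioxolan-2-yl)undec-2-ynoate
Conditions: TBSCl, imidazole, DMF, rt
Reagents that add atoms: tert-butyldimethylsilyl chloride, CC(C)(C)[Si](C)(C)Cl
Why: Standard silylation of a secondary alcohol, which keeps the hydroxyl from consuming the silyl ketene acetal diene in the cycloaddition and does not affect the stereocentre.

Step 7
Reactants: 11 methyl (E)-3-methoxybut-2-enoate
Product: 13 (E)-1,3-dimethoxy-1-(trimethylsilyloxy)buta-1,3-diene, via lithium dienolate 12 (not isolated)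
Conditions: LiN(i-Pr)2 (1.1 equiv), THF, −78 °C; Me3SiCl, −78 °C to rt; pentane, filter, distil under reduced pressure
Reagents that add atoms: chlorotrimethylsilane, C[Si](C)(C)Cl
Why: γ-Deprotonation of the vinylogous ester gives the extended enolate, and O-silylation traps it as the silyl ketene acetal diene (Brassard-type diene), a standard one-step preparation.

Step 8
Reactants: 10 methyl (R)-5-(tert-butyldimethylsilyloxy)-11-(2-butyl-1,3-dioxolan-2-yl)undec-2-ynoate; 13 (E)-1,3-dimethoxy-1-(trimethylsilyloxy)buta-1,3-diene
Product: 16 methyl 6-[(R)-2-(tert-butyldimethylsilyloxy)-8-(2-butyl-1,3-dioxolan-2-yl)octyl]-2-hydroxy-4-methoxybenzoate, via Diels–Alder adduct 14 (not isolated), via cyclohexadienone 15 (not isolated)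
Conditions: 13 (3 equiv), toluene, 130 °C, sealed tube, base-washed glassware; then SiO2, CH2Cl2, rt
Reagents that add atoms: none
Why: This is a thermal normal-electron-demand Diels–Alder addition of a 1,1,3-trioxygenated diene to an acetylenic ester, the established route to 4-methoxysalicylates. Bond formation is asynchronous: the CH2 terminus of 13, which has the largest HOMO coefficient, attacks the β-carbon of the ynoate (C5–C4a) and the ketene acetal carbon then joins the α-carbon (C8–C8a), so the benzene ring is closed by an intermolecular [4+2] annulation giving a six-membered carbocycle. Adduct 14 is a cyclohexa-1,4-diene with a mixed methyl silyl ketal at C8; it should collapse with loss of methoxytrimethylsilane to dienone 15, which enolises irreversibly to the phenol, helped by the hydrogen bond to the ester carbonyl. No stereocentre is created in 16 (the ketal carbon of 14 is transient), and the C3 carbinol centre, separated from the reacting carbons by the C4 methylene and protected as the silyl ether, is carried through unchanged. The only selectivity needed is regiochemical, and it is secured by matching the electron-rich diene terminus with the ester-polarised alkyne, which places the ester between the C8 hydroxyl and the side chain and the methoxy group at C6. Excess diene and acid-free conditions should compensate for the modest dienophilicity of a β-alkyl ynoate.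

Step 9
Reactants: 16 methyl 6-[(R)-2-(tert-butyldimethylsilyloxy)-8-(2-butyl-1,3-dioxolan-2-yl)octyl]-2-hydroxy-4-methoxybenzoate
Product: 19 (R)-8-hydroxy-6-methoxy-3-(7-oxoundecyl)isochroman-1-one, via keto silyl ether 17 (not isolated), via hydroxy keto ester 18 (not isolated)
Conditions: 2 M aq. HCl/THF (1:4), 45 °C; then cat. p-TsOH, toluene, 60 °C to complete ring closure
Reagents that add atoms: water, O
Why: Aqueous acid should hydrolyse the dioxolane (the ketone oxygen comes from water), cleave the secondary silyl ether and catalyse intramolecular transesterification of the freed C3 hydroxyl onto the neighbouring methyl ester to close the six-membered lactone (C1–O2); no bond at C3 is broken, so the (R) configuration is retained.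

## Compound list

1 | 8-nonenoic acid | C=CCCCCCCC(=O)O | starting material
2 | non-8-enoyl chloride | C=CCCCCCCC(=O)Cl | intermediate
3 | tridec-12-en-5-one | C=CCCCCCCC(=O)CCCC | intermediate
4 | 2-butyl-2-(oct-7-en-1-yl)-1,3-dioxolane | C=CCCCCCCC1(CCCC)OCCO1 | intermediate
5 | rac-2-[6-(2-butyl-1,3-dioxolan-2-yl)hexyl]oxirane | CCCCC1(OCCO1)CCCCCCC2CO2 | intermediate
6 | (R)-2-[6-(2-butyl-1,3-dioxolan-2-yl)hexyl]oxirane | CCCCC1(OCCO1)CCCCCC[C@@H]2CO2 | intermediate
7 | methyl propiolate | C#CC(=O)OC | starting material
8 | methyl 3-lithiopropiolate | [Li]C#CC(=O)OC | intermediate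
9 | methyl (R)-11-(2-butyl-1,3-dioxolan-2-yl)-5-hydroxyundec-2-ynoate | CCCCC1(OCCO1)CCCCCC[C@@H](O)CC#CC(=O)OC | intermediate
10 | methyl (R)-5-(tert-butyldimethylsilyloxy)-11-(2-butyl-1,3-dioxolan-2-yl)undec-2-ynoate | CCCCC1(OCCO1)CCCCCC[C@@H](O[Si](C)(C)C(C)(C)C)CC#CC(=O)OC | intermediate
11 | methyl (E)-3-methoxybut-2-enoate | CO/C(C)=C/C(=O)OC | starting material
12 | lithium 1,3-dimethoxybuta-1,3-dien-1-olate | C=C(OC)/C=C(\OC)[O-].[Li+] | intermediate
13 | (E)-1,3-dimethoxy-1-(trimethylsilyloxy)buta-1,3-diene | C=C(OC)/C=C(\OC)O[Si](C)(C)C | intermediate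
14 | methyl 2-[(R)-2-(tert-butyldimethylsilyloxy)-8-(2-butyl-1,3-dioxolan-2-yl)octyl]-4,6-dimethoxy-6-(trimethylsilyloxy)cyclohexa-1,4-diene-1-carboxylate (both epimers at the ketal carbon) | CCCCC1(OCCO1)CCCCCC[C@@H](O[Si](C)(C)C(C)(C)C)CC2=C(C(=O)OC)C(OC)(O[Si](C)(C)C)C=C(OC)C2 | intermediate
15 | methyl 2-[(R)-2-(tert-butyldimethylsilyloxy)-8-(2-butyl-1,3-dioxolan-2-yl)octyl]-4-methoxy-6-oxocyclohexa-1,4-diene-1-carboxylate | CCCCC1(OCCO1)CCCCCC[C@@H](O[Si](C)(C)C(C)(C)C)CC2=C(C(=O)OC)C(=O)C=C(OC)C2 | intermediate
16 | methyl 6-[(R)-2-(tert-butyldimethylsilyloxy)-8-(2-butyl-1,3-dioxolan-2-yl)octyl]-2-hydroxy-4-methoxybenzoate | CCCCC1(OCCO1)CCCCCC[C@@H](O[Si](C)(C)C(C)(C)C)Cc2cc(OC)cc(O)c2C(=O)OC | intermediate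
17 | methyl 6-[(R)-2-(tert-butyldimethylsilyloxy)-9-oxotridecyl]-2-hydroxy-4-methoxybenzoate | CCCCC(=O)CCCCCC[C@@H](O[Si](C)(C)C(C)(C)C)Cc1cc(OC)cc(O)c1C(=O)OC | intermediate
18 | methyl 2-hydroxy-6-[(R)-2-hydroxy-9-oxotridecyl]-4-methoxybenzoate | CCCCC(=O)CCCCCC[C@@H](O)Cc1cc(OC)cc(O)c1C(=O)OC | intermediate
19 | (R)-8-hydroxy-6-methoxy-3-(7-oxoundecyl)isochroman-1-one | CCCCC(=O)CCCCCC[C@@H]1Cc2cc(OC)cc(O)c2C(=O)O1 | target

## Step count

Total step count: 9. Longest linear sequence: 8 steps (steps 1–6, 8 and 9, from 8-nonenoic acid); step 7 is a one-step side branch.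

## Steps most likely to fail

**Step 8 (cycloaddition and aromatisation).** The β-alkyl ynoate may add too slowly while diene 13 is lost to thermal decomposition or protodesilylation, and part of the adduct may aromatise by loss of trimethylsilanol instead of methoxytrimethylsilane, which would leave C8 as a methyl ether. The fallback sets out from 10 and keeps the same ring construction, but moves the differentiation of the two oxygens to a later step. Compound 10 is heated neat at 140 °C with an excess of commercial 1-methoxy-1,3-bis(trimethylsilyloxy)buta-1,3-diene and worked up with silica, which should give the resorcylate methyl 6-[(R)-2-(tert-butyldimethylsilyloxy)-8-(2-butyl-1,3-dioxolan-2-yl)octyl]-2,4-dihydroxybenzoate F1. The C6 hydroxyl, para to the ester, is then methylated selectively with MeI (1.1 equiv) and K2CO3 in acetone at rt; the C8 hydroxyl is held in a hydrogen bond to the ester carbonyl and should not react. This comes back to the route at 16.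

**Step 5 (epoxide opening with lithiated propiolate).** The lithiated propiolate may decompose before it opens the epoxide, or BF3·OEt2 may attack the dioxolane. The fallback sets out from 6 and uses no Lewis acid. Opening with LiC≡CH·H2NCH2CH2NH2 in DMSO at rt should give (R)-10-(2-butyl-1,3-dioxolan-2-yl)dec-1-yn-4-ol F2. Silylation with TBSCl and imidazole in DMF gives tert-butyl{[(R)-10-(2-butyl-1,3-dioxolan-2-yl)dec-1-yn-4-yl]oxy}dimethylsilane F3. Deprotonation with n-BuLi in THF at −78 °C gives the lithium acetylide of this silyl ether F4, which is acylated with methyl chloroformate. This comes back to the route at 10.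

**Step 9 (one-pot deprotection and lactonisation).** Lactonisation of the hydrogen-bonded, doubly ortho-substituted ester may be incomplete under aqueous acid, or the freed ketone may undergo acid-promoted self-condensation on prolonged heating. The fallback sets out from 16 and separates the events under different activation. Bu4NF in THF at 0 °C to rt removes the silyl group, and the resulting alkoxide should close onto the ester to give (R)-3-[6-(2-butyl-1,3-dioxolan-2-yl)hexyl]-8-hydroxy-6-methoxyisochroman-1-one F5. The dioxolane is then removed with pyridinium p-toluenesulfonate in acetone/H2O at 50 °C. This comes back to the route at 19.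

## Further compounds

F1 | step 8 | methyl 6-[(R)-2-(tert-butyldimethylsilyloxy)-8-(2-butyl-1,3-dioxolan-2-yl)octyl]-2,4-dihydroxybenzoate | CCCCC1(OCCO1)CCCCCC[C@@H](O[Si](C)(C)C(C)(C)C)Cc2cc(O)cc(O)c2C(=O)OC
F2 | step 5 | (R)-10-(2-butyl-1,3-dioxolan-2-yl)dec-1-yn-4-ol | CCCCC1(OCCO1)CCCCCC[C@@H](O)CC#C
F3 | step 5 | tert-butyl{[(R)-10-(2-butyl-1,3-dioxolan-2-yl)dec-1-yn-4-yl]oxy}dimethylsilane | CCCCC1(OCCO1)CCCCCC[C@@H](O[Si](C)(C)C(C)(C)C)CC#C
F4 | step 5 | lithium acetylide of F3 | CCCCC1(OCCO1)CCCCCC[C@@H](O[Si](C)(C)C(C)(C)C)CC#C[Li]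
F5 | step 9 | (R)-3-[6-(2-butyl-1,3-dioxolan-2-yl)hexyl]-8-hydroxy-6-methoxyisochroman-1-one | CCCCC1(OCCO1)CCCCCC[C@@H]2Cc3cc(OC)cc(O)c3C(=O)O2
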